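**Plan**
- Cuts: after two benzyl groups and one acetate are removed, the retrosynthesis breaks the aryl C5–O bond of the depsidone ester. It then breaks the C4–O diaryl ether bond, the C6–CH2OH and C3 carbons of ring B, and the two carboxyl carbons of ring A.
- Enabling feature: on ring B the ester oxygen sits on C5, ortho to the ether carbon C4 and meta to the C7 phenol, and C4 is para to that phenol. Oxidising the phenol therefore lets the ring-A carboxyl land on C4 and turns C5–H into the β-carbon of a C7 dienone.
- Forward order: both benzene rings are bought. The γ-lactone closes first (step 5), the rings are joined by SNAr (step 7), C6 is formylated, and the seven-membered ring closes last (step 12) by way of a six-membered spiro ring.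
- Stereochemistry: the target has no stereocentre. The spiro carbon of 19 arises racemic and becomes planar again in the same flask.

Key step: step 12

Remark on the chemistry: the SMILES of conneotricone holds no stereocentre and no stereogenic double bond, so the compound is achiral and no enantiomer has to be chosen.
Numbering: ring B is numbered as a phthalide throughout. C1 is the lactone C=O, C3 the CH2, then C3a, C4 (ether O), C5 (ester O), C6 (CH2OH), C7 (OH) and C7a.

**Step 1**
Reactants: 1 3-fluoro-5-methylphenol
Product: 2 1-(benzyloxy)-3-fluoro-5-methylbenzene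
Conditions: BnBr, K2CO3, DMF, rt
Reagents that add atoms: benzyl bromide, BrCc1ccccc1
Why: Williamson ether synthesis; benzyl is chosen because it should survive LDA at −78 °C, iodine(III) and trifluoroacetic acid and leaves by hydrogenolysis at the end.

**Step 2**
Reactants: 2 1-(benzyloxy)-3-fluoro-5-methylbenzene
Product: 3 5-(benzyloxy)-2-bromo-1-fluoro-3-methylbenzene
Conditions: NBS, MeCN, 0 °C → rt, dark
Reagents that add atoms: N-bromosuccinimide, O=C1CCC(=O)N1Br
Why: Electrophilic aromatic bromination with NBS in a polar solvent goes para to the alkoxy group, the strongest donor, as is usual for 3,5-disubstituted aryl ethers, which places bromine between F and CH3.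

**Step 3**
Reactants: 3 5-(benzyloxy)-2-bromo-1-fluoro-3-methylbenzene
Product: 5 benzyl 6-(benzyloxy)-3-bromo-2-fluoro-4-methylbenzoate, via aryllithium 4 (not isolated)
Conditions: LDA, THF, −78 °C; ClCO2Bn, −78 °C → rt
Reagents that add atoms: benzyl chloroformate, O=C(Cl)OCc1ccccc1
Why: Directed ortho-metalation: the single C–H flanked by fluorine and the alkoxy group is by far the most acidic, LDA does not exchange the bromide, and at −78 °C the aryllithium is acylated by the chloroformate before it can lose LiF.

**Step 4**
Reactants: 5 benzyl 6-(benzyloxy)-3-bromo-2-fluoro-4-methylbenzoate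
Product: 7 3-benzyl 1-tert-butyl 4-(benzyloxy)-2-fluoro-6-methylbenzene-1,3-dicarboxylate, via arylmagnesium chloride 6 (not isolated)
Conditions: iPrMgCl·LiCl, THF, −20 °C; Boc2O, −20 °C → rt
Reagents that add atoms: di-tert-butyl dicarbonate, CC(C)(C)OC(=O)OC(=O)OC(C)(C)C
Why: Bromine–magnesium exchange with the turbo-Grignard reagent is accelerated by the ortho fluorine and tolerates the doubly ortho-substituted benzyl ester, and acylation of the arylmagnesium by Boc2O gives a tert-butyl ester that is orthogonal to the benzyl ester.

**Step 5**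
Reactants: 8 2,5-dimethoxybenzoic acid; 9 paraformaldehyde (formaldehyde)
Product: 12 4,7-dimethoxyisobenzofuran-1(3H)-one, via dilithio salt 10 (not isolated), via hydroxymethyl acid 11 (not isolated)
Conditions: s-BuLi (2.2 equiv), TMEDA, THF, −78 °C; (CH2O)n, −78 °C → rt; 2 M HCl, rt
Reagents that add atoms: none
Why: Directed ortho-metalation of the unprotected benzoic acid takes the C–H that lies between the lithium carboxylate and the 5-methoxy group, hydroxymethylation follows, and the ortho-hydroxymethyl acid lactonises on acidification.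

**Step 6**
Reactants: 12 4,7-dimethoxyisobenzofuran-1(3H)-one
Product: 13 4,7-dihydroxyisobenzofuran-1(3H)-one
Conditions: BBr3, CH2Cl2, −78 °C → rt; H2O
Reagents that add atoms: none
Why: Lewis-acid cleavage of aryl methyl ethers, routinely used on methoxyphthalides, and any lactone opened at the benzylic C–O bond closes again on aqueous work-up.

**Step 7**
Reactants: 7 3-benzyl 1-tert-butyl 4-(benzyloxy)-2-fluoro-6-methylbenzene-1,3-dicarboxylate; 13 4,7-dihydroxyisobenzofuran-1(3H)-one
Product: 14 3-benzyl 1-tert-butyl 4-(benzyloxy)-2-[(7-hydroxy-1-oxo-1,3-dihydroisobenzofuran-4-yl)oxy]-6-methylbenzene-1,3-dicarboxylate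
Conditions: K2CO3, DMSO, 70 °C, Ar
Reagents that add atoms: none
Why: Nucleophilic aromatic substitution (addition–elimination): fluorine lies between two esters and meta to both donors of ring A, and of the two phenoxides of 13 the one at C4 reacts because the one at C7 is delocalised into and bound to the lactone carbonyl, as in the selective 5-O-alkylation of 2,5-dihydroxybenzoates.

**Step 8**
Reactants: 14 diaryl ether from step 7; 9 paraformaldehyde (formaldehyde)
Product: 15 3-benzyl 1-tert-butyl 4-(benzyloxy)-2-[(6-formyl-7-hydroxy-1-oxo-1,3-dihydroisobenzofuran-4-yl)oxy]-6-methylbenzene-1,3-dicarboxylate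
Conditions: MgCl2, Et3N, (CH2O)n, MeCN, reflux; 1 M HCl
Reagents that add atoms: none
Why: Casnati–Skattebøl ortho-formylation: the magnesium phenoxide delivers formaldehyde only ortho to C7–O, where C6 is the single free site, a second formaldehyde accepts hydride to give the aldehyde, and running this after step 7 avoids the C5 attack that a free or methylated C4 oxygen would direct.

**Step 9**
Reactants: 15 aldehyde from step 8
Product: 16 3-benzyl 1-tert-butyl 4-(benzyloxy)-2-{[7-hydroxy-6-(hydroxymethyl)-1-oxo-1,3-dihydroisobenzofuran-4-yl]oxy}-6-methylbenzene-1,3-dicarboxylate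
Conditions: NaBH4, THF–MeOH, 0 °C
Reagents that add atoms: none
Why: Chemoselective borohydride reduction of an aldehyde, which leaves the two hindered esters and the phthalide untouched at 0 °C.

**Step 10**
Reactants: 16 salicyl alcohol from step 9
Product: 17 3-benzyl 1-tert-butyl 2-{[6-(acetoxymethyl)-7-hydroxy-1-oxo-1,3-dihydroisobenzofuran-4-yl]oxy}-4-(benzyloxy)-6-methylbenzene-1,3-dicarboxylate
Conditions: Ac2O (1.05 equiv), pyridine, CH2Cl2, 0 °C
Reagents that add atoms: acetic anhydride, CC(=O)OC(C)=O
Why: Chemoselective O-acetylation: the primary benzylic alcohol is the better neutral nucleophile, C7–OH is flanked on both sides and hydrogen-bonded to the lactone carbonyl, and any phenolic acetate should pass its acyl group to the neighbouring alcohol by O→O migration through a six-membered transition state.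

**Step 11**
Reactants: 17 acetate from step 10
Product: 18 2-{[6-(acetoxymethyl)-7-hydroxy-1-oxo-1,3-dihydroisobenzofuran-4-yl]oxy}-4-(benzyloxy)-3-[(benzyloxy)carbonyl]-6-methylbenzoic acid
Conditions: TFA–CH2Cl2 (1:3), rt
Reagents that add atoms: none
Why: Acidolysis of the tert-butyl ester through the tert-butyl cation frees only the carboxyl next to the ring-A methyl group, while benzyl ester, benzyl ether, acetate and phthalide are stable to these conditions.

**Step 12**
Reactants: 18 diaryl ether carboxylic acid with free C7 phenol and C5–H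
Product: 20 conneotricone benzyl ether, benzyl ester and O-acetate (depsidone with C5–O–C(=O), C6–CH2OAc and free C7–OH), via spiro quinone monoketal 19 (not isolated)
Conditions: PhI(OCOCF3)2 (1.0 equiv), 4 Å MS, CH2Cl2–(CF3)2CHOH, −20 → 0 °C; then TFA, 0 °C → rt, one flask
Reagents that add atoms: none
Why: Proposed new method: ligand exchange of PIFA at the C7 phenol and loss of iodobenzene make C4, the para carbon that the aryloxy group stabilises, electrophilic, and the ring-A carboxyl closes on it (6-exo-trig) to the racemic spiro benzodioxinone quinone monoketal 19, which is iodine(III) dearomatising spirolactonisation of a phenol extended to an aryloxy-bearing carbon. In 19 the carbon C5 is the β-carbon of the C7 dienone and the only ring-B carbon that still bears hydrogen. A bridged dioxolanylium ion is judged too strained, because the carbonyl oxygen of the six-membered lactone points away from C5, so the shift is planned stepwise: trifluoroacetic acid opens the C4–O(acyl) bond reversibly, trifluoroacetate caps the aryloxy-stabilised cation and so restores the dienone, and the freed carboxyl adds to C5 (7-exo-trig oxa-Michael), which forms the aryl–O ester bond and the seven-membered ring. Loss of trifluoroacetate from C4 and of the C5 proton rearomatises ring B irreversibly, so that the preceding equilibria should drain into 20; the closest known types are the acid-induced 1,2-acyloxy shift of quinol esters, Thiele–Winter acetoxylation and the addition–elimination of heteronucleophiles on quinone monoketals. The step needs an acyloxy group and not the aryloxy group to leave C4, and C5 and not C3a to be attacked: carboxylate and trifluoroacetate are far better leaving groups than the phenoxide, sieves keep out the water that would give the quinone, the tether reaches only C4, C5 and C3a, and addition at the fully substituted C3a cannot be followed by proton loss. No stereocentre is left, since the spiro carbon of 19 becomes an sp2 ring carbon again, and PIFA is used up before the acid is added so that the product phenol is not oxidised further.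

**Step 13**
Reactants: 20 depsidone acetate from step 12
Product: 21 conneotricone benzyl ether and benzyl ester (C6–CH2OH free)
Conditions: LiOH, THF–H2O, 0 °C; 1 M HCl
Reagents that add atoms: none
Why: Saponification (BAc2): the unhindered primary acetate is attacked faster than the aroyl carbonyls of depsidone and benzyl ester, each of which lies between two ortho substituents, the C7 phenoxide formed first deactivates the phthalide carbonyl and makes ring B a poorer leaving group, and water rather than an alcohol is the nucleophile so that no benzylic ether can form.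

**Step 14**
Reactants: 21 conneotricone benzyl ether and benzyl ester
Product: 22 conneotricone
Conditions: H2 (1 atm), Pd/C, THF–EtOAc, rt
Reagents that add atoms: none
Why: Catalytic hydrogenolysis of the benzyl aryl ether and the benzyl ester; the C6–CH2OH and C3–O benzylic bonds sit on a hexasubstituted ring that cannot lie flat on the catalyst, and the neutral medium avoids decarboxylation of the 2,6-dioxygenated benzoic acid.

**Compound list**
1 | 3-fluoro-5-methylphenol | Cc1cc(O)cc(F)c1 | starting material
2 | 1-(benzyloxy)-3-fluoro-5-methylbenzene | Cc1cc(OCc2ccccc2)cc(F)c1 | intermediate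
3 | 5-(benzyloxy)-2-bromo-1-fluoro-3-methylbenzene | Cc1cc(OCc2ccccc2)cc(F)c1Br | intermediate
4 | [6-(benzyloxy)-3-bromo-2-fluoro-4-methylphenyl]lithium | Cc1cc(OCc2ccccc2)c([Li])c(F)c1Br | intermediate
5 | benzyl 6-(benzyloxy)-3-bromo-2-fluoro-4-methylbenzoate | Cc1cc(OCc2ccccc2)c(C(=O)OCc2ccccc2)c(F)c1Br | intermediate
6 | {4-(benzyloxy)-3-[(benzyloxy)carbonyl]-2-fluoro-6-methylphenyl}magnesium chloride | Cc1cc(OCc2ccccc2)c(C(=O)OCc2ccccc2)c(F)c1[Mg]Cl | intermediate
7 | 3-benzyl 1-tert-butyl 4-(benzyloxy)-2-fluoro-6-methylbenzene-1,3-dicarboxylate | Cc1cc(OCc2ccccc2)c(C(=O)OCc2ccccc2)c(F)c1C(=O)OC(C)(C)C | intermediate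
8 | 2,5-dimethoxybenzoic acid | COc1ccc(OC)c(C(=O)O)c1 | starting material
9 | paraformaldehyde (formaldehyde) | C=O | starting material
10 | lithium 2-lithio-3,6-dimethoxybenzoate | COc1ccc(OC)c(C(=O)O[Li])c1[Li] | intermediate
11 | 2-(hydroxymethyl)-3,6-dimethoxybenzoic acid | COc1ccc(OC)c(C(=O)O)c1CO | intermediate
12 | 4,7-dimethoxyisobenzofuran-1(3H)-one | COc1ccc(OC)c2c1COC2=O | intermediate
13 | 4,7-dihydroxyisobenzofuran-1(3H)-one | Oc1ccc(O)c2c1COC2=O | intermediate
14 | 3-benzyl 1-tert-butyl 4-(benzyloxy)-2-[(7-hydroxy-1-oxo-1,3-dihydroisobenzofuran-4-yl)oxy]-6-methylbenzene-1,3-dicarboxylate | Cc1cc(OCc2ccccc2)c(C(=O)OCc2ccccc2)c(Oc2ccc(O)c3c2COC3=O)c1C(=O)OC(C)(C)C | intermediate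
15 | 3-benzyl 1-tert-butyl 4-(benzyloxy)-2-[(6-formyl-7-hydroxy-1-oxo-1,3-dihydroisobenzofuran-4-yl)oxy]-6-methylbenzene-1,3-dicarboxylate | Cc1cc(OCc2ccccc2)c(C(=O)OCc2ccccc2)c(Oc2cc(C=O)c(O)c3c2COC3=O)c1C(=O)OC(C)(C)C | intermediate
16 | 3-benzyl 1-tert-butyl 4-(benzyloxy)-2-{[7-hydroxy-6-(hydroxymethyl)-1-oxo-1,3-dihydroisobenzofuran-4-yl]oxy}-6-methylbenzene-1,3-dicarboxylate | Cc1cc(OCc2ccccc2)c(C(=O)OCc2ccccc2)c(Oc2cc(CO)c(O)c3c2COC3=O)c1C(=O)OC(C)(C)C | intermediate
17 | 3-benzyl 1-tert-butyl 2-{[6-(acetoxymethyl)-7-hydroxy-1-oxo-1,3-dihydroisobenzofuran-4-yl]oxy}-4-(benzyloxy)-6-methylbenzene-1,3-dicarboxylate | Cc1cc(OCc2ccccc2)c(C(=O)OCc2ccccc2)c(Oc2cc(COC(C)=O)c(O)c3c2COC3=O)c1C(=O)OC(C)(C)C | intermediate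
18 | 2-{[6-(acetoxymethyl)-7-hydroxy-1-oxo-1,3-dihydroisobenzofuran-4-yl]oxy}-4-(benzyloxy)-3-[(benzyloxy)carbonyl]-6-methylbenzoic acid | Cc1cc(OCc2ccccc2)c(C(=O)OCc2ccccc2)c(Oc2cc(COC(C)=O)c(O)c3c2COC3=O)c1C(=O)O | intermediate
19 | benzyl (±)-6'-(acetoxymethyl)-7-(benzyloxy)-5-methyl-1',4,7'-trioxo-1',7'-dihydro-3'H,4H-spiro[1,3-benzodioxine-2,4'-isobenzofuran]-8-carboxylate (racemic; ring-B C4 bears the aryl oxygen and the acyloxy oxygen of ring A) | Cc1cc(OCc2ccccc2)c(C(=O)OCc2ccccc2)c2c1C(=O)OC1(O2)C=C(COC(C)=O)C(=O)C2=C1COC2=O | intermediate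
20 | conneotricone benzyl ether, benzyl ester and O-acetate (depsidone; ring A CH3, OBn, CO2Bn; ring B C5–O–C(=O), C6–CH2OAc, C7–OH, fused γ-lactone) | Cc1cc(OCc2ccccc2)c(C(=O)OCc2ccccc2)c2c1C(=O)Oc1c(COC(C)=O)c(O)c3c(c1O2)COC3=O | intermediate
21 | conneotricone benzyl ether and benzyl ester (C6–CH2OH free) | Cc1cc(OCc2ccccc2)c(C(=O)OCc2ccccc2)c2c1C(=O)Oc1c(CO)c(O)c3c(c1O2)COC3=O | intermediate
22 | conneotricone (achiral) | Cc1cc(O)c(C(=O)O)c2c1C(=O)Oc1c(CO)c(O)c3c(c1O2)COC3=O | target

**Total step count:** 14
**Longest linear sequence:** 12 (steps 1–4 and 7–14, from 1)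

**Steps most likely to fail**

**Step 12.**
- What may go wrong:
  - The ketal may ionise with loss of the ring-A aryloxy group and collapse to the quinone.
  - Traces of water may hydrolyse the ketal.
  - The neighbouring acetate carbonyl may capture C5 in place of the carboxyl.
  - The spiro ketal may resist reclosure at C5.
- Fallback, known chemistry only; it sets out from 12 and 7 and returns at 21. The third ring-B oxygen is installed before the rings are joined, and the seven-membered ring is closed by classical lactonisation.
  - Bromination of 12 (Br2, AcOH) should go ortho to the unconjugated C4 methoxy group, as in 2,5-dimethoxybenzoates, to give 5-bromo-4,7-dimethoxyphthalide F1.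
  - Palladium-catalysed hydroxylation (KOH, dioxane–water, then acid to reclose the lactone) gives 5-hydroxy-4,7-dimethoxyphthalide F2, and BBr3 gives 4,5,7-trihydroxyphthalide F3.
  - Fully deprotonated F3 (excess K2CO3, DMSO, argon) is arylated by 7 to give the C5-hydroxy diaryl ether F4. The C4 phenoxide is the only one not conjugated with the lactone carbonyl and is the most nucleophilic. A Smiles equilibrium would lead to the same isomer, because it leaves the better stabilised C5 phenoxide free.
  - TFA frees the hydroxy acid F5. DCC then closes the ring on C5–OH (C7–OH is out of reach) to the C6-unsubstituted depsidone F6.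
  - Casnati–Skattebøl formylation at C6, the only free position, gives the depsidone aldehyde F7, and NaBH4 at low temperature reduces it to 21.

**Step 7.**
- What may go wrong:
  - Addition to the fluorine-bearing carbon may be slow, because both flanking esters are twisted out of conjugation.
  - Arylation may compete at C7–O.
  - The hydroquinone anion may be oxidised by air.
- Fallback; it sets out from 5 and returns at 14. The carboxyl next to the methyl group is carried one oxidation level lower as a smaller and more strongly activating formyl group.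
  - The arylmagnesium 6 made from 5 is quenched with DMF to give benzyl 6-(benzyloxy)-2-fluoro-3-formyl-4-methylbenzoate F8.
  - SNAr with 13 under milder conditions gives the diaryl ether aldehyde F9.
  - Pinnick oxidation (NaClO2, NaH2PO4, 2-methyl-2-butene) gives the diaryl ether acid F10.
  - O-alkylative esterification with N,N-dimethylformamide di-tert-butyl acetal, which is insensitive to the hindrance at the carboxyl carbon, gives 14.

**Step 13.**
- What may go wrong:
  - Opening of the seven-membered aryl ester may compete with acetate cleavage.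
  - The benzylic position may be lost through quinone methide formation.
- Fallback; it sets out from 20 and returns at 22. The order of the last two operations is reversed, so that the substrate protects itself electronically.
  - Hydrogenolysis of 20 gives O-acetylconneotricone F11.
  - In dilute aqueous carbonate the ring-A phenoxide of F11 stands para to the depsidone carbonyl and deactivates it as a vinylogous carbonate, and the molecule is a trianion. Only the acetate next to the C7 phenoxide is then cleaved, and acidification precipitates 22.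

**Further compounds**
F1 | step 12 | 5-bromo-4,7-dimethoxyisobenzofuran-1(3H)-one | COc1c(Br)cc(OC)c2c1COC2=O
F2 | step 12 | 5-hydroxy-4,7-dimethoxyisobenzofuran-1(3H)-one | COc1c(O)cc(OC)c2c1COC2=O
F3 | step 12 | 4,5,7-trihydroxyisobenzofuran-1(3H)-one | Oc1c(O)cc(O)c2c1COC2=O
F4 | step 12 | 3-benzyl 1-tert-butyl 4-(benzyloxy)-2-[(5,7-dihydroxy-1-oxo-1,3-dihydroisobenzofuran-4-yl)oxy]-6-methylbenzene-1,3-dicarboxylate | Cc1cc(OCc2ccccc2)c(C(=O)OCc2ccccc2)c(Oc2c(O)cc(O)c3c2COC3=O)c1C(=O)OC(C)(C)C
F5 | step 12 | 4-(benzyloxy)-3-[(benzyloxy)carbonyl]-2-[(5,7-dihydroxy-1-oxo-1,3-dihydroisobenzofuran-4-yl)oxy]-6-methylbenzoic acid | Cc1cc(OCc2ccccc2)c(C(=O)OCc2ccccc2)c(Oc2c(O)cc(O)c3c2COC3=O)c1C(=O)O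
F6 | step 12 | C6-unsubstituted depsidone (benzyl ether, benzyl ester, free C7–OH) | Cc1cc(OCc2ccccc2)c(C(=O)OCc2ccccc2)c2c1C(=O)Oc1cc(O)c3c(c1O2)COC3=O
F7 | step 12 | C6-formyl depsidone (benzyl ether, benzyl ester, free C7–OH) | Cc1cc(OCc2ccccc2)c(C(=O)OCc2ccccc2)c2c1C(=O)Oc1c(C=O)c(O)c3c(c1O2)COC3=O
F8 | step 7 | benzyl 6-(benzyloxy)-2-fluoro-3-formyl-4-methylbenzoate | Cc1cc(OCc2ccccc2)c(C(=O)OCc2ccccc2)c(F)c1C=O
F9 | step 7 | benzyl 6-(benzyloxy)-3-formyl-2-[(7-hydroxy-1-oxo-1,3-dihydroisobenzofuran-4-yl)oxy]-4-methylbenzoate | Cc1cc(OCc2ccccc2)c(C(=O)OCc2ccccc2)c(Oc2ccc(O)c3c2COC3=O)c1C=O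
F10 | step 7 | 4-(benzyloxy)-3-[(benzyloxy)carbonyl]-2-[(7-hydroxy-1-oxo-1,3-dihydroisobenzofuran-4-yl)oxy]-6-methylbenzoic acid | Cc1cc(OCc2ccccc2)c(C(=O)OCc2ccccc2)c(Oc2ccc(O)c3c2COC3=O)c1C(=O)O
F11 | step 13 | O-acetylconneotricone | Cc1cc(O)c(C(=O)O)c2c1C(=O)Oc1c(COC(C)=O)c(O)c3c(c1O2)COC3=O
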